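## The problem

The target 21 is a furofuran lignan: two tetrahydrofuran rings cis-fused through one C–C bond (a 2,6-diaryl-3,7-dioxabicyclo[3.3.0]octane), both aryl groups on the convex face, in the (7R,8S,7'R,8'S) series. Lignan numbering is used throughout: C7 and C7' are the benzylic O–CH carbons on the phenol ring (ring A) and the prenyloxy ring (ring B), C8 and C8' the ring-fusion CH carbons, C9 (on C8) and C9' (on C8') the O–CH2 carbons; O1 joins C7 to C9' in ring 1 and O2 joins C7' to C9 in ring 2. Of the four contiguous stereocentres, C8' follows from C8 because the fusion can only be cis, and C8 can be controlled by its neighbour C7 in a ring closure. C7' is out of reach of C7 and cannot be set by hydride addition to a ring 2 oxocarbenium ion, which would come from the convex face and leave ring B endo; it must be set by a reagent before ring 2 closes and then be kept with retention. The core is C2-symmetric but the two aryl groups differ, so a route through a symmetric diphenol ends in a statistical mono-prenylation; the rings are better told apart from the first C–C bond on. The groups at risk are the two benzylic C–O bonds, each para to an oxygen substituent (acid ionisation with epimerisation, hydrogenolysis), the prenyl ether (an electron-rich trisubstituted alkene, open to electrophilic radicals, boranes, Lewis acids and hydrogenation) and the free phenol (oxidants). The enabling feature: with ring 1 written as its C9' lactone and C7' as a ketone, C8' is the central carbon of a 1,3-dicarbonyl unit and C8–C9 is a vinyl group on C7, so a 1-arylallyl aroylacetate holds every skeletal carbon and one-electron oxidation at C8' can close ring 1 onto the vinyl group.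

## Retrosynthesis

**Phenol substituents last (21 ⇒ 20 ⇒ 18 + 19 ⇒ 17).** The O–Si bond on ring A, the O–prenyl bond on ring B and, behind it, an O–benzyl bond are cut. Carrying the prenyl ether from the start would save two steps, but its alkene is a better acceptor for the electrophilic radical of the key step than the acyloxy-substituted vinyl group, and it would also meet borane and BF3·OEt2. Ring B is therefore carried as a benzyl ether and ring A as a triisopropylsilyl ether: 17 is debenzylated to 18, the only free phenol is alkylated with prenyl bromide 19 to give 20, and fluoride releases 21. The forward hydrogenolysis must spare the two benzylic ring C–O bonds.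

**C9' back to the lactone level (17 ⇒ 16 ⇒ 15).** No skeletal bond is cut; the C9' methylene is traced to lactol 16 and lactone 15. The lactone is what the key step delivers, and it makes C8' α to a carbonyl group, the only state in which C8' can still be corrected. The forward reduction (two steps) must not ionise the benzylic ethers.

**Ring 2 through C9–O2 (15 ⇒ 14 ⇒ 13 ⇒ 12).** Cutting C9–O2 gives a C7' carbinol and a C9 iodide (12). The neighbouring cut, C7'–O2, would run forward through a benzylic cation and leave C7' to chance; the C9–O2 cut keeps C7' out of the reaction, so a preset carbinol is carried over with retention. The difficulty is that in lactone 12 the C8' and C8 substituents are trans, so O2 cannot reach C9. The forward step therefore opens the lactone with methanol (13), closes ring 2 in the open chain (14), and lets the ester α-centre C8' equilibrate until the one epimer that can relactonise is drained off as 15.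

**C7' and the sacrificial bond (12 ⇒ 11 ⇒ 10).** The carbinol is traced to ketone 11, and the C9–I and C8'–H bonds to the cyclopropane bond C8'–C9 of 10. Iodide serves twice, as the nucleophile that opens the doubly activated ring and as the leaving group for O2. The ketone is reduced only after the opening, because it is half of the activation. The forward reduction must be catalyst-controlled and free of base.

**Key disconnection (10 ⇒ 9).** C8–C8' and C8'–C9 are cut together, which opens both the lactone and the cyclopropane and returns the open-chain β-keto ester 9 with a single stereocentre (C7). Polar alternatives for C8–C8' (conjugate addition, aldol) would need C9 at a higher oxidation level and a second chiral input. Here an oxidant turns a CH2 between two carbonyl groups and a vinyl group into two rings, two C–C bonds and two stereocentres, with the spare bond placed on C9, which is not a stereocentre.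

**The aroylacetate (9 ⇒ 8 ⇒ 6 + 7).** The C8'–C7' bond is cut (aldol addition, then oxidation of 8). The neighbouring cut, the ester C–O bond, would need hot transesterification of a 1-arylallyl alcohol with an aroylacetate, with the risk of Carroll rearrangement and allylic transposition. The aldol route runs at −78 °C and uses acetate 6 and O-benzylvanillin 7 directly.

**The allylic acetate (6 ⇒ 4 + 5 ⇒ 2 + 3 ⇒ 1).** The acetyl C–O bond is cut enzymatically, which sets C7; the acetyl group from vinyl acetate 5 is not waste, since its two carbons become C9' and C8'. Racemic alcohol 4 comes from aldehyde 2 and vinylmagnesium bromide 3 (C7–C8), and 2 from vanillin 1.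

## Roads not taken

**Alternative 1:** Both aryl–carbon bonds (C7–ring A, C7'–ring B) are cut from a preformed C2-symmetric bicyclic bis-acetal. Forward, BF3·OEt2 ionises the two anomeric acetates in turn and an arylzinc reagent adds from the convex face each time, giving the bis-silyl ether A1. The merits are real: the route is convergent and probably shorter than the chosen one, and the aryl group enters as the nucleophile, so it ends exo by the same facial preference that makes hydride reductions fail. Its weak point for this target is symmetry. The two anomeric positions are equivalent, so two different aryl groups cannot be introduced cleanly, and A1 carries two identical silyl ethers; after desilylation the single prenyl group has to be put on by a statistical alkylation with recycling. The enantiopure bis-acetal core must also be made separately. In step count and in control of C7 and C7' this road is at least as good; the chosen plan sets against it that ring A and ring B are different from the first C–C bond and that no statistical step occurs.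

**Alternative 2:** C8–C8' and a sacrificial C7–C7' bond are cut, leading back to a mixed bis-cinnamate on a threitol acetonide tether of the appropriate handedness. Forward, irradiation or triplet sensitisation closes the all-trans head-to-head cyclobutane A2 inside a ten-membered tether ring. The two aryl groups are differentiated from the outset by sequential esterification, the tether from tartaric acid gives absolute control at C8 and C8', and the step count is lower on paper than here. The weak points lie after the key step. The C7–C7' bond, joining two stereocentres, must be cleaved selectively, which in practice means single-electron oxidation of an aryl group, with the acetoxy and prenyloxy rings differing in oxidation potential. Both benzylic cations must then be trapped by the C9 and C9' oxygen atoms with exo selectivity, so C7 and C7' are both set under ionising conditions with no control element. The prenyl alkene is exposed to light, sensitiser and oxidant, and E/Z isomerisation and regiochemistry of the [2+2] step are open. The chosen plan is longer but sets each stereocentre by a defined element and opens its sacrificial bond by polar chemistry at a carbon that is not a stereocentre.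

**Alternative 3:** C9'–C8' and C7–C8 are cut, leading back to an acyclic allylic diol whose C7 oxygen carries the methoxymethyl group that supplies C9'. Forward, SnCl4 ionises the acetal, the alkene attacks the oxocarbenium carbon (Prins), and C7 migrates to the cationic C8 (pinacol shift with ring contraction), releasing C9 as an aldehyde in the formyl tetrahydrofuran A3. This is the most economical construction of ring 1: three stereocentres from one ordered transition state, C7' already in place, and a short endgame. Against it stand the precursor and the phenols. The open-chain substrate needs three carbinol stereocentres and a defined alkene before the key step. The migrating and ionising centres are electron-rich benzylic carbons under SnCl4. Both phenols emerge as pivalates, which are unlike but not chemically distinguishable, so an exchange of protecting groups is needed before mono-prenylation. The C8 aldehyde is also epimerisable. In stereochemical elegance and step count for the core this road is as good as or better than the chosen one; the chosen plan offers a much simpler precursor (two aldehydes, a vinyl Grignard reagent, vinyl acetate, one resolution) and built-in differentiation of the phenols.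

Key step: step 6

Assumption: Candida antarctica lipase B is taken to follow its usual size preference (aryl large, vinyl medium), so the acetylated enantiomer is (R), and the (S)-oxazaborolidine is taken to treat the aryl group as the large ketone substituent.

## Route

Step 1
Reactants: 1 vanillin
Product: 2 3-methoxy-4-[(triisopropylsilyl)oxy]benzaldehyde
Conditions: TIPSCl, imidazole, DMF, rt
Reagents that add atoms: triisopropylsilyl chloride (TIPSCl), CC(C)[Si](Cl)(C(C)C)C(C)C
Why: Imidazole-promoted O-silylation of the phenol; the aryl triisopropylsilyl ether should survive Grignard and amide bases, warm AcOH, borane, i-Bu2AlH, BF3·OEt2 at low temperature and brief methanolic carbonate, and is removed last by fluoride.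

Step 2
Reactants: 2 3-methoxy-4-[(triisopropylsilyl)oxy]benzaldehyde; 3 vinylmagnesium bromide
Product: 4 rac-1-{3-methoxy-4-[(triisopropylsilyl)oxy]phenyl}prop-2-en-1-ol
Conditions: THF, −78 °C to 0 °C; aq. NH4Cl
Reagents that add atoms: none
Why: Grignard 1,2-addition to an aryl aldehyde forms C7–C8; the alcohol is racemic and is resolved in the next step.

Step 3
Reactants: 4 rac-1-{3-methoxy-4-[(triisopropylsilyl)oxy]phenyl}prop-2-en-1-ol; 5 vinyl acetate
Product: 6 (R)-1-{3-methoxy-4-[(triisopropylsilyl)oxy]phenyl}prop-2-en-1-yl acetate
Conditions: Candida antarctica lipase B (immobilised), vinyl acetate (3 equiv), t-BuOMe, 30 °C, stopped near half conversion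
Reagents that add atoms: none
Why: Lipase-catalysed kinetic resolution by irreversible transesterification; with aryl as the large and vinyl as the medium group the (R)-alcohol is acetylated, which sets C7, while the (S)-enantiomer of 4 stays unreacted and is removed by chromatography. The transferred acetyl group supplies C9' and C8'.

Step 4
Reactants: 6 (R)-1-{3-methoxy-4-[(triisopropylsilyl)oxy]phenyl}prop-2-en-1-yl acetate; 7 4-(benzyloxy)-3-methoxybenzaldehyde
Product: 8 (R)-1-{3-methoxy-4-[(triisopropylsilyl)oxy]phenyl}prop-2-en-1-yl 3-[4-(benzyloxy)-3-methoxyphenyl]-3-hydroxypropanoate (both epimers at the new carbinol)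
Conditions: LiN(i-Pr)2, THF, −78 °C; then 7, −78 °C; AcOH quench at −78 °C
Reagents that add atoms: none
Why: Lithium enolate aldol addition of an acetate ester to an aromatic aldehyde forms C8'–C7'; at −78 °C neither Ireland–Claisen rearrangement nor self-condensation of the allylic acetate enolate should compete, and the new carbinol centre is left uncontrolled because it is oxidised next.

Step 5
Reactants: 8 (R)-1-{3-methoxy-4-[(triisopropylsilyl)oxy]phenyl}prop-2-en-1-yl 3-[4-(benzyloxy)-3-methoxyphenyl]-3-hydroxypropanoate
Product: 9 (R)-1-{3-methoxy-4-[(triisopropylsilyl)oxy]phenyl}prop-2-en-1-yl 3-[4-(benzyloxy)-3-methoxyphenyl]-3-oxopropanoate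
Conditions: Dess–Martin periodinane (1.2 equiv), CH2Cl2, 0 °C to rt
Reagents that add atoms: none
Why: Dess–Martin oxidation of a β-hydroxy ester to the β-keto ester under non-basic conditions that leave the allylic ester, the silyl ether and the benzyl ether alone.

Step 6
Reactants: 9 (R)-1-{3-methoxy-4-[(triisopropylsilyl)oxy]phenyl}prop-2-en-1-yl 3-[4-(benzyloxy)-3-methoxyphenyl]-3-oxopropanoate
Product: 10 (1S,4R,5R)-1-[4-(benzyloxy)-3-methoxybenzoyl]-4-{3-methoxy-4-[(triisopropylsilyl)oxy]phenyl}-3-oxabicyclo[3.1.0]hexan-2-one
Conditions: Mn(OAc)3·2H2O (2.2 equiv), Cu(OAc)2·H2O (1.0 equiv), degassed AcOH, 60 °C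
Reagents that add atoms: none
Why: Mn(OAc)3 (trivalent manganese) enolises the aroylacetate and oxidises the enolate to a manganese-bound C8' radical, which adds 5-exo-trig to the vinyl group and closes lactone ring 1 through C8–C8'. The primary C9 radical is intercepted by Cu(OAc)2 (divalent copper) and oxidised to an alkylcopper or cation equivalent, which the enol carbon C8' of the still enolisable keto lactone attacks in a 3-exo closure, forming the cyclopropane bond C8'–C9 with loss of a proton. The closest known reaction type is the Mn(OAc)3/Cu(OAc)2 oxidative cyclisation of allylic and 1-arylallyl acetoacetates to 1-acyl-3-oxabicyclo[3.1.0]hexan-2-ones. C8 is set by C7: in the chair-like 5-exo transition state the aryl group on the allylic carbon sits pseudo-equatorial, the normal outcome for a 4-substituted hex-5-enyl radical, which puts C9 trans to the aryl group. C8' is then fixed by geometry, because a three-membered ring can only be cis-fused to the lactone. The step needs 5-exo over 6-endo closure (normal for a terminal vinyl group), the trans relation at C7/C8 (secured by the aryl group) and the absence of a second alkene (secured by carrying ring B as its benzyl ether). Two equivalents of Mn(OAc)3 are consumed.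

Step 7
Reactants: 10 (1S,4R,5R)-1-[4-(benzyloxy)-3-methoxybenzoyl]-4-{3-methoxy-4-[(triisopropylsilyl)oxy]phenyl}-3-oxabicyclo[3.1.0]hexan-2-one
Product: 11 (3S,4R,5R)-3-[4-(benzyloxy)-3-methoxybenzoyl]-4-(iodomethyl)-5-{3-methoxy-4-[(triisopropylsilyl)oxy]phenyl}oxolan-2-one
Conditions: MgI2 (2 equiv), THF, 0 °C to rt; AcOH (excess) at −40 °C, then aqueous work-up
Reagents that add atoms: magnesium iodide (MgI2), [Mg+2].[I-].[I-]
Why: Homoconjugate (SN2-type) opening of the doubly activated cyclopropane by iodide at the unhindered methylene C9, with magnesium chelating both carbonyl oxygens of the enolate; protonation with AcOH in the cold removes the enolate before it can re-close. C8' becomes an epimerisable CH that settles trans to the iodomethyl group; C7 and C8 are untouched.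

Step 8
Reactants: 11 (3S,4R,5R)-3-[4-(benzyloxy)-3-methoxybenzoyl]-4-(iodomethyl)-5-{3-methoxy-4-[(triisopropylsilyl)oxy]phenyl}oxolan-2-one
Product: 12 (3S,4R,5R)-3-{(R)-[4-(benzyloxy)-3-methoxyphenyl](hydroxy)methyl}-4-(iodomethyl)-5-{3-methoxy-4-[(triisopropylsilyl)oxy]phenyl}oxolan-2-one
Conditions: (S)-2-methyl-CBS-oxazaborolidine [(S)-1-methyl-3,3-diphenyltetrahydro-1H,3H-pyrrolo[1,2-c][1,3,2]oxazaborole] (0.2 equiv), BH3·SMe2 (1.2 equiv), THF, −30 °C; MeOH quench
Reagents that add atoms: none
Why: Corey–Bakshi–Shibata reduction of an aryl ketone; with the aryl group as the large substituent the (S)-catalyst should deliver hydride to give the (7'R)-carbinol, which sets C7'. The medium is free of base, so the iodide is not displaced by an enolate, and the lactone is reduced much more slowly than the catalyst-bound ketone.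

Step 9
Reactants: 12 (3S,4R,5R)-3-{(R)-[4-(benzyloxy)-3-methoxyphenyl](hydroxy)methyl}-4-(iodomethyl)-5-{3-methoxy-4-[(triisopropylsilyl)oxy]phenyl}oxolan-2-one
Product: 15 (3R,3aS,6R,6aR)-6-[4-(benzyloxy)-3-methoxyphenyl]-3-{3-methoxy-4-[(triisopropylsilyl)oxy]phenyl}tetrahydro-1H,3H-furo[3,4-c]furan-1-one, via acyclic iodo dihydroxy methyl ester 13 (not isolated), via tetrahydrofuran methyl ester 14 (not isolated)
Conditions: K2CO3 (2 equiv), MeOH, 0 °C to rt; then solvent exchange, DBU (0.3 equiv), toluene, 60 °C
Reagents that add atoms: none
Why: In trans-lactone 12 the C7' oxygen cannot reach C9, but reversible methanolysis of the lactone gives open-chain 13, in which the C7' alkoxide displaces iodide (intramolecular Williamson etherification, 5-exo-tet, retention at C7') to give 14 without any enolate being formed while the iodide is present. DBU then equilibrates the ester α-centre C8', and only the epimer with the ester cis to the C7 side chain can lactonise onto the C7 hydroxyl (acyl substitution, retention at C7), so the material drains into cis-fused lactone 15 with ring B trans to C9', i.e. exo.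

Step 10
Reactants: 15 (3R,3aS,6R,6aR)-6-[4-(benzyloxy)-3-methoxyphenyl]-3-{3-methoxy-4-[(triisopropylsilyl)oxy]phenyl}tetrahydro-1H,3H-furo[3,4-c]furan-1-one
Product: 16 (3R,3aS,6R,6aR)-6-[4-(benzyloxy)-3-methoxyphenyl]-3-{3-methoxy-4-[(triisopropylsilyl)oxy]phenyl}tetrahydro-1H,3H-furo[3,4-c]furan-1-ol (both anomers)
Conditions: i-Bu2AlH (1.2 equiv), CH2Cl2, −78 °C; aq. potassium sodium tartrate
Reagents that add atoms: none
Why: Partial reduction of a γ-lactone to the lactol; the tetrahedral aluminium alkoxide is stable at −78 °C, and the anomeric centre is removed in the next step.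

Step 11
Reactants: 16 (3R,3aS,6R,6aR)-6-[4-(benzyloxy)-3-methoxyphenyl]-3-{3-methoxy-4-[(triisopropylsilyl)oxy]phenyl}tetrahydro-1H,3H-furo[3,4-c]furan-1-ol
Product: 17 (1R,3aS,4R,6aS)-1-[4-(benzyloxy)-3-methoxyphenyl]-4-{3-methoxy-4-[(triisopropylsilyl)oxy]phenyl}tetrahydro-1H,3H-furo[3,4-c]furan
Conditions: Et3SiH (3 equiv), BF3·OEt2 (1.5 equiv), CH2Cl2, −78 °C to −40 °C
Reagents that add atoms: none
Why: Ionic hydrogenation of a lactol: BF3·OEt2 ionises the anomeric hydroxyl to the C9' oxocarbenium ion and Et3SiH delivers hydride; C9' becomes a CH2 group, so no stereocentre is at stake, and the low temperature is meant to keep the benzylic C–O bonds from ionising.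

Step 12
Reactants: 17 (1R,3aS,4R,6aS)-1-[4-(benzyloxy)-3-methoxyphenyl]-4-{3-methoxy-4-[(triisopropylsilyl)oxy]phenyl}tetrahydro-1H,3H-furo[3,4-c]furan
Product: 18 2-methoxy-4-[(1R,3aS,4R,6aS)-4-{3-methoxy-4-[(triisopropylsilyl)oxy]phenyl}tetrahydro-1H,3H-furo[3,4-c]furan-1-yl]phenol
Conditions: H2 (1 atm), Pd/C (10%), EtOAc, rt, stopped at full conversion
Reagents that add atoms: none
Why: Hydrogenolysis of an aryl benzyl ether over palladium on carbon under neutral conditions, which should be much faster than cleavage of the dialkyl benzylic ethers of the bicycle; the silyl ether is inert.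

Step 13
Reactants: 18 2-methoxy-4-[(1R,3aS,4R,6aS)-4-{3-methoxy-4-[(triisopropylsilyl)oxy]phenyl}tetrahydro-1H,3H-furo[3,4-c]furan-1-yl]phenol; 19 prenyl bromide (1-bromo-3-methylbut-2-ene)
Product: 20 (1R,3aS,4R,6aS)-1-{3-methoxy-4-[(3-methylbut-2-en-1-yl)oxy]phenyl}-4-{3-methoxy-4-[(triisopropylsilyl)oxy]phenyl}tetrahydro-1H,3H-furo[3,4-c]furan
Conditions: K2CO3, acetone, rt
Reagents that add atoms: none
Why: Williamson ether synthesis (SN2 O-alkylation of the phenoxide with an allylic bromide); ring B carries the only free phenol, so no selectivity question arises.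

Step 14
Reactants: 20 (1R,3aS,4R,6aS)-1-{3-methoxy-4-[(3-methylbut-2-en-1-yl)oxy]phenyl}-4-{3-methoxy-4-[(triisopropylsilyl)oxy]phenyl}tetrahydro-1H,3H-furo[3,4-c]furan
Product: 21 2-methoxy-4-[(1R,3aS,4R,6aS)-4-{3-methoxy-4-[(3-methylbut-2-en-1-yl)oxy]phenyl}tetrahydro-1H,3H-furo[3,4-c]furan-1-yl]phenol (the target)
Conditions: Bu4NF, THF, 0 °C; aqueous work-up
Reagents that add atoms: none
Why: Fluoride-induced cleavage of the aryl silyl ether; the prenyl ether and the furofuran are inert to Bu4NF, and no stereocentre is touched.

## Compound list

1 | vanillin | COc1cc(C=O)ccc1O | starting material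
2 | 3-methoxy-4-[(triisopropylsilyl)oxy]benzaldehyde | COc1cc(C=O)ccc1O[Si](C(C)C)(C(C)C)C(C)C | intermediate
3 | vinylmagnesium bromide | C=C[Mg]Br | starting material
4 | rac-1-{3-methoxy-4-[(triisopropylsilyl)oxy]phenyl}prop-2-en-1-ol | COc1cc(C(O)C=C)ccc1O[Si](C(C)C)(C(C)C)C(C)C | intermediate
5 | vinyl acetate | C=COC(C)=O | starting material
6 | (R)-1-{3-methoxy-4-[(triisopropylsilyl)oxy]phenyl}prop-2-en-1-yl acetate | COc1cc([C@@H](C=C)OC(C)=O)ccc1O[Si](C(C)C)(C(C)C)C(C)C | intermediate
7 | 4-(benzyloxy)-3-methoxybenzaldehyde (O-benzylvanillin) | COc1cc(C=O)ccc1OCc1ccccc1 | starting material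
8 | (R)-1-{3-methoxy-4-[(triisopropylsilyl)oxy]phenyl}prop-2-en-1-yl 3-[4-(benzyloxy)-3-methoxyphenyl]-3-hydroxypropanoate (carbinol epimers) | COc1cc([C@@H](C=C)OC(=O)CC(O)c2ccc(OCc3ccccc3)c(OC)c2)ccc1O[Si](C(C)C)(C(C)C)C(C)C | intermediate
9 | (R)-1-{3-methoxy-4-[(triisopropylsilyl)oxy]phenyl}prop-2-en-1-yl 3-[4-(benzyloxy)-3-methoxyphenyl]-3-oxopropanoate | COc1cc([C@@H](C=C)OC(=O)CC(=O)c2ccc(OCc3ccccc3)c(OC)c2)ccc1O[Si](C(C)C)(C(C)C)C(C)C | intermediate
10 | (1S,4R,5R)-1-[4-(benzyloxy)-3-methoxybenzoyl]-4-{3-methoxy-4-[(triisopropylsilyl)oxy]phenyl}-3-oxabicyclo[3.1.0]hexan-2-one | COc1cc([C@@H]2OC(=O)[C@@]3(C(=O)c4ccc(OCc5ccccc5)c(OC)c4)C[C@@H]23)ccc1O[Si](C(C)C)(C(C)C)C(C)C | intermediate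
11 | (3S,4R,5R)-3-[4-(benzyloxy)-3-methoxybenzoyl]-4-(iodomethyl)-5-{3-methoxy-4-[(triisopropylsilyl)oxy]phenyl}oxolan-2-one | COc1cc([C@@H]2OC(=O)[C@H](C(=O)c3ccc(OCc4ccccc4)c(OC)c3)[C@H]2CI)ccc1O[Si](C(C)C)(C(C)C)C(C)C | intermediate
12 | (3S,4R,5R)-3-{(R)-[4-(benzyloxy)-3-methoxyphenyl](hydroxy)methyl}-4-(iodomethyl)-5-{3-methoxy-4-[(triisopropylsilyl)oxy]phenyl}oxolan-2-one | COc1cc([C@@H]2OC(=O)[C@H]([C@@H](O)c3ccc(OCc4ccccc4)c(OC)c3)[C@H]2CI)ccc1O[Si](C(C)C)(C(C)C)C(C)C | intermediate
13 | methyl (2S,3R)-2-{(R)-[4-(benzyloxy)-3-methoxyphenyl](hydroxy)methyl}-3-{(R)-hydroxy{3-methoxy-4-[(triisopropylsilyl)oxy]phenyl}methyl}-4-iodobutanoate | COc1cc([C@H](O)[C@H](CI)[C@@H]([C@@H](O)c2ccc(OCc3ccccc3)c(OC)c2)C(=O)OC)ccc1O[Si](C(C)C)(C(C)C)C(C)C | intermediate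
14 | methyl (2R,3S,4S)-2-[4-(benzyloxy)-3-methoxyphenyl]-4-{(R)-hydroxy{3-methoxy-4-[(triisopropylsilyl)oxy]phenyl}methyl}oxolane-3-carboxylate | COc1cc([C@H](O)[C@@H]2CO[C@@H](c3ccc(OCc4ccccc4)c(OC)c3)[C@H]2C(=O)OC)ccc1O[Si](C(C)C)(C(C)C)C(C)C | intermediate
15 | (3R,3aS,6R,6aR)-6-[4-(benzyloxy)-3-methoxyphenyl]-3-{3-methoxy-4-[(triisopropylsilyl)oxy]phenyl}tetrahydro-1H,3H-furo[3,4-c]furan-1-one | COc1cc([C@@H]2OC(=O)[C@@H]3[C@H]2CO[C@H]3c2ccc(OCc3ccccc3)c(OC)c2)ccc1O[Si](C(C)C)(C(C)C)C(C)C | intermediate
16 | (3R,3aS,6R,6aR)-6-[4-(benzyloxy)-3-methoxyphenyl]-3-{3-methoxy-4-[(triisopropylsilyl)oxy]phenyl}tetrahydro-1H,3H-furo[3,4-c]furan-1-ol (anomers) | COc1cc([C@@H]2OC(O)[C@@H]3[C@H]2CO[C@H]3c2ccc(OCc3ccccc3)c(OC)c2)ccc1O[Si](C(C)C)(C(C)C)C(C)C | intermediate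
17 | (1R,3aS,4R,6aS)-1-[4-(benzyloxy)-3-methoxyphenyl]-4-{3-methoxy-4-[(triisopropylsilyl)oxy]phenyl}tetrahydro-1H,3H-furo[3,4-c]furan | COc1cc([C@@H]2OC[C@@H]3[C@H]2CO[C@H]3c2ccc(OCc3ccccc3)c(OC)c2)ccc1O[Si](C(C)C)(C(C)C)C(C)C | intermediate
18 | 2-methoxy-4-[(1R,3aS,4R,6aS)-4-{3-methoxy-4-[(triisopropylsilyl)oxy]phenyl}tetrahydro-1H,3H-furo[3,4-c]furan-1-yl]phenol | COc1cc([C@@H]2OC[C@@H]3[C@H]2CO[C@H]3c2ccc(O)c(OC)c2)ccc1O[Si](C(C)C)(C(C)C)C(C)C | intermediate
19 | prenyl bromide (1-bromo-3-methylbut-2-ene) | CC(C)=CCBr | starting material
20 | (1R,3aS,4R,6aS)-1-{3-methoxy-4-[(3-methylbut-2-en-1-yl)oxy]phenyl}-4-{3-methoxy-4-[(triisopropylsilyl)oxy]phenyl}tetrahydro-1H,3H-furo[3,4-c]furan | COc1cc([C@@H]2OC[C@@H]3[C@H]2CO[C@H]3c2ccc(OCC=C(C)C)c(OC)c2)ccc1O[Si](C(C)C)(C(C)C)C(C)C | intermediate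
21 | 2-methoxy-4-[(1R,3aS,4R,6aS)-4-{3-methoxy-4-[(3-methylbut-2-en-1-yl)oxy]phenyl}tetrahydro-1H,3H-furo[3,4-c]furan-1-yl]phenol (CNP0185952.2) | COc1cc([C@@H]2OC[C@@H]3[C@H]2CO[C@H]3c2ccc(OCC=C(C)C)c(OC)c2)ccc1O | target

## Step count and least certain steps

Total step count: 14. Longest linear sequence: 14 steps, from vanillin 1 (3, 5, 7 and 19 are bought).

**Step 6 (key step).** The most likely failure is slow 5-exo closure of the ester-linked radical (the ester prefers its s-trans conformer), so that oligomerisation, α-acetoxylation or over-oxidation compete. The electron-rich 1-arylallyl ester may also ionise in warm acetic acid, with loss of optical purity at C7 or 1,3-transposition. Fallback: the same two bonds are made by a metal carbenoid instead of a radical. Setting out from 9, diazo transfer (4-acetamidobenzenesulfonyl azide, Et3N, MeCN) should give the α-diazo-β-keto ester F1, and Rh2(OAc)4 (dirhodium tetraacetate, 1 mol%) in CH2Cl2 at rt should cyclopropanate the vinyl group intramolecularly and return to the route at 10. No acid or heat is involved; the C7/C8 relation then depends on the fit of substrate and catalyst, and a minor diastereomer would have to be separated.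

**Step 7.** The most likely failure is reversal of the ring opening: the magnesium enolate re-closes on C9 through carbon, or through the ketone oxygen to a bicyclic enol ether, faster than it is protonated. Fallback: an oxygen nucleophile that cannot leave again. Setting out from 10, CsOAc with AcOH in DMF at 60 °C should add acetate to C9 and give the acetoxymethyl keto lactone F2. The reduction of step 8 should then give the (7'R)-carbinol acetate F3. Butanolysis with Candida antarctica lipase B (n-BuOH, t-BuOMe) removes the primary acetate without base and gives the diol F4. An Appel reaction (I2, PPh3, imidazole, CH2Cl2, 0 °C), selective for the primary alcohol, returns to the route at 12.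

**Step 8.** The most likely failure is poor facial selectivity, because the catalyst must override the bias of the adjacent C8' centre and possible chelation between the two carbonyl groups; slow reduction of the lactone is a second risk. Fallback: diastereomer separation with recycling instead of catalyst control. Setting out from 11, Zn(BH4)2 in Et2O at −20 °C (no base present) should give both carbinols, which are diastereomers and separable on silica. 12 goes on; the (7'S)-epimer F5 is oxidised back to 11 with Dess–Martin periodinane and reduced again.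

**Step 9.** The most likely failure lies in the second stage: incomplete equilibration at C8', incomplete lactonisation, or β-elimination of O2 from the ester enolate, which would open ring 2. In the first stage, methanolysis of the aryl silyl ether and fragmentation of the C7 alkoxide toward the iodide are possible. Fallback: correct C8' at the aldehyde level instead of the ester level. Setting out from 12, only the carbonate stage is run and 14 is isolated; i-Bu2AlH (CH2Cl2, −78 °C) reduces its ester to the aldehyde F6. Next to an aldehyde, C8' equilibrates with a trace of Et3N at rt, and the epimer with the formyl group cis to the C7 side chain is captured by the C7 hydroxyl as the lactol, which returns to the route at 16 and makes step 10 unnecessary.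

**Step 11.** The most likely failure is ionisation of the benzylic C7–O1 or C7'–O2 bond by BF3·OEt2, since each is para to an oxygen substituent, with epimerisation or reductive ring opening as the result. Fallback: no Lewis acid. Setting out from 15, LiAlH4 (THF, 0 °C) should give the diol F7. MsCl (1.05 equiv) in pyridine at 0 °C sulfonylates the primary hydroxyl, and the C7 hydroxyl displaces the mesylate (5-exo-tet, retention at C7), returning to the route at 17.

## Further compounds

F1 | step 6 | (R)-1-{3-methoxy-4-[(triisopropylsilyl)oxy]phenyl}prop-2-en-1-yl 3-[4-(benzyloxy)-3-methoxyphenyl]-2-diazo-3-oxopropanoate | COc1cc([C@@H](C=C)OC(=O)C(=[N+]=[N-])C(=O)c2ccc(OCc3ccccc3)c(OC)c2)ccc1O[Si](C(C)C)(C(C)C)C(C)C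
F2 | step 7 | (3S,4S,5R)-4-(acetoxymethyl)-3-[4-(benzyloxy)-3-methoxybenzoyl]-5-{3-methoxy-4-[(triisopropylsilyl)oxy]phenyl}oxolan-2-one | COc1cc([C@@H]2OC(=O)[C@H](C(=O)c3ccc(OCc4ccccc4)c(OC)c3)[C@H]2COC(C)=O)ccc1O[Si](C(C)C)(C(C)C)C(C)C
F3 | step 7 | (3S,4S,5R)-4-(acetoxymethyl)-3-{(R)-[4-(benzyloxy)-3-methoxyphenyl](hydroxy)methyl}-5-{3-methoxy-4-[(triisopropylsilyl)oxy]phenyl}oxolan-2-one | COc1cc([C@@H]2OC(=O)[C@H]([C@@H](O)c3ccc(OCc4ccccc4)c(OC)c3)[C@H]2COC(C)=O)ccc1O[Si](C(C)C)(C(C)C)C(C)C
F4 | step 7 | (3S,4S,5R)-3-{(R)-[4-(benzyloxy)-3-methoxyphenyl](hydroxy)methyl}-4-(hydroxymethyl)-5-{3-methoxy-4-[(triisopropylsilyl)oxy]phenyl}oxolan-2-one | COc1cc([C@@H]2OC(=O)[C@H]([C@@H](O)c3ccc(OCc4ccccc4)c(OC)c3)[C@H]2CO)ccc1O[Si](C(C)C)(C(C)C)C(C)C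
F5 | step 8 | (3S,4R,5R)-3-{(S)-[4-(benzyloxy)-3-methoxyphenyl](hydroxy)methyl}-4-(iodomethyl)-5-{3-methoxy-4-[(triisopropylsilyl)oxy]phenyl}oxolan-2-one | COc1cc([C@@H]2OC(=O)[C@H]([C@H](O)c3ccc(OCc4ccccc4)c(OC)c3)[C@H]2CI)ccc1O[Si](C(C)C)(C(C)C)C(C)C
F6 | step 9 | (2R,3S,4S)-2-[4-(benzyloxy)-3-methoxyphenyl]-4-{(R)-hydroxy{3-methoxy-4-[(triisopropylsilyl)oxy]phenyl}methyl}oxolane-3-carbaldehyde | COc1cc([C@H](O)[C@@H]2CO[C@@H](c3ccc(OCc4ccccc4)c(OC)c3)[C@H]2C=O)ccc1O[Si](C(C)C)(C(C)C)C(C)C
F7 | step 11 | [(2R,3S,4S)-2-[4-(benzyloxy)-3-methoxyphenyl]-4-{(R)-hydroxy{3-methoxy-4-[(triisopropylsilyl)oxy]phenyl}methyl}oxolan-3-yl]methanol | COc1cc([C@H](O)[C@@H]2CO[C@@H](c3ccc(OCc4ccccc4)c(OC)c3)[C@@H]2CO)ccc1O[Si](C(C)C)(C(C)C)C(C)C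
A1 | alternative 1 | (1R,3aS,4R,6aS)-1,4-bis{4-[(tert-butyldimethylsilyl)oxy]-3-methoxyphenyl}tetrahydro-1H,3H-furo[3,4-c]furan (bis-silyl ether of the unprenylated diphenol) | COc1cc([C@@H]2OC[C@@H]3[C@H]2CO[C@H]3c2ccc(O[Si](C)(C)C(C)(C)C)c(OC)c2)ccc1O[Si](C)(C)C(C)(C)C
A2 | alternative 2 | tethered all-trans head-to-head cyclobutane diester on a threitol acetonide (ring A as acetate, ring B as prenyl ether; the structure does not show the hand of the tether) | CC(=O)Oc1ccc([C@H]2[C@@H]3C(=O)OCC4OC(C)(C)OC4COC(=O)[C@H]3[C@@H]2c2ccc(OCC=C(C)C)c(OC)c2)cc1OC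
A3 | alternative 3 | 2-aryl-3-formyl-4-[aryl(tert-butyldimethylsilyloxy)methyl]tetrahydrofuran, both phenols as pivalates | CC(C)(C)C(=O)Oc1ccc([C@@H]2OC[C@@H]([C@@H](O[Si](C)(C)C(C)(C)C)c3ccc(OC(=O)C(C)(C)C)c(OC)c3)[C@H]2C=O)cc1OC
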